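Ask when G stops rising in this flask, how high it stands then, and how fast it sinks afterwards.

| flask | E | G | remark | time |
|---|---|---|---|---|
| south | 0.070 M | 0.50 mM | run made earlier |  |
| north-east | 0.11 M | 0.50 mM | run made earlier |  |
| flask | 0.050 M | 0.500 mM |  | 6.0 h |

| run | time / h | G / % | E / % |
|---|---|---|---|
| south | 0.0667 | 86.5 | 13.3 |
| south | 0.333 | 93.1 | 0.8 |
| south | 1.50 | 86.0 | 2.3 |
| south | 8.00 | 76.5 | 0 |
| north-east | 0.0667 | 97.9 | 1.7 |
| north-east | 0.333 | 93.9 | 0.8 |
| north-east | 1.50 | 89.5 | 0 |
| north-east | 8.00 | 80.5 | 1.8 |

(each reading ± 1 percentage point)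

1. time up to 6.0 h at which G stands highest
2. the amount of G, in percent of the E charged, at that time
3. the first time at which G reaches 68 %, in the same percent

- amounts and yields of G count Z too
- given per volume of solution although it is solid: Z
- steps thought possible: E + G -> 2 G; E -> G; G <-> D; Z <-> G

Compare two rates at one moment: what E, the limiting reagent, feeds into G, and what leaves G as D. Late on, the first fades with the concentration cE, and G stands at its top where the two are equal. With nothing leaving, that top is 101 %, charge plus seed.

For the sinking that follows, solve two extreme versions in your head. If G leaves as a fixed share, the late stretch of the two runs gives a mean of 0.0172 h⁻¹. If crystals hold dissolved G at a steady level, a fixed amount leaves instead: 1.02 mM h⁻¹ in the south run and 1.52 mM h⁻¹ in the north-east run. Their mean, 1.27 mM h⁻¹, is the drain as read from these two runs, the amount of G, crystals counted, lost per hour. With a scatter of 1 percentage point on each reading, these two runs do not part the two versions. My own reckoning puts this flask near the drain while Z stands, which is 0.0255 h⁻¹ of the charge, steeper than the share.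

The forecast put the top at 97.5 % at 0.15 h and the asked level at 0.075 h, and called the fall “roughly independent of concentration”. On the fall, my reckoning differs from it.

This flask tops at 96.5 % at 0.141 h and reaches the asked level at 0.0735 h, within the margins of the forecast. The return of D to G leaves that top unchanged.

    E + G → 2 G (k = 24.9 L mol⁻¹ min⁻¹)
    E → G (k = 3.98 × 10⁻⁵ min⁻¹)
    G ⇌ D (K = 33.0, k = 0.00959 min⁻¹)
    Z ⇌ G, rate k4*(cs4 - [G]) while solid is left; crystals form when [G] > cs4 (solubility = 2.70 mM, k = 0.0782 min⁻¹)

At 3.00 h this flask holds 82.9 % G. Reckoned with the drain, that becomes 75.2 % at 6.00 h, and the flask gives 75.6 %.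

Read the same flask at 15 h: the drain from 75.6 % gives 52.7 %. The computed G there is 55.6 %, with Z at 50.7 %.

The numbers in the tables come from a simulation with constants of no real substance; scatter was added.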